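**Retrosynthetic overview**
1. Target 18 ⇐ one acid operation on the cis-dihydrobenzofuran 16: loss of five MOM groups, loss of the surplus benzyl group on O4, and epimerisation at C2 (cis → trans); C3 is not touched.
2. 16 ⇐ key step: enantioselective dirhodium-carbene 1,5-C–H insertion of diaryldiazomethane 15 (from hydrazone 14) into an ArO–CH2Ar bond; this makes the C2–C3 bond, closes the dihydrofuran ring and sets C3.
3. 14 ⇐ ring C aryllithium 11 + ring A benzonitrile 8 (ketimine, then exchange with hydrazine).
4. 8 ⇐ twofold SNAr of benzylic alcohol 3 on the difluoro stilbene nitrile 7; 7 ⇐ Heck coupling of 4-bromo-2,6-difluorobenzonitrile with styrene 5.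
5. Ring order: the four benzene rings are bought; the only ring made is the dihydrofuran, closed in step 8.

Ring letters: A = benzo ring of the dihydrobenzofuran, B = aryl on C2, C = aryl on C3, D = aryl of the styryl group.
Assumption: Rh2(R-PTAD)4, dirhodium tetrakis[(R)-(1-adamantyl)(phthalimido)acetate], is taken to give the (2S,3R) cis product; if the sense of induction is the opposite, the mirror-image catalyst Rh2(S-PTAD)4 is used and nothing else changes.

**Route**

Step 1
Reactants: 1 vanillin (4-hydroxy-3-methoxybenzaldehyde)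
Product: 2 3-methoxy-4-(methoxymethoxy)benzaldehyde
Conditions: MOMCl (1.3 equiv), iPr2NEt (1.5 equiv), CH2Cl2, 0 °C → rt
Reagents that add atoms: chloromethyl methyl ether (MOMCl), COCCl
Why: Williamson-type O-alkylation of the phenol by the reactive α-chloro ether gives the MOM acetal, which survives every basic, organometallic and oxidative step that follows.

Step 2
Reactants: 2 3-methoxy-4-(methoxymethoxy)benzaldehyde
Product: 3 [3-methoxy-4-(methoxymethoxy)phenyl]methanol
Conditions: NaBH4, MeOH, 0 °C
Reagents that add atoms: none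
Why: Hydride reduction of the aldehyde gives the benzylic alcohol without touching the acetal.

Step 3
Reactants: 4 2-methoxy-4-vinylphenol
Product: 5 4-ethenyl-2-methoxy-1-(methoxymethoxy)benzene
Conditions: MOMCl (1.3 equiv), iPr2NEt (1.5 equiv), BHT (trace), CH2Cl2, 0 °C → rt
Reagents that add atoms: chloromethyl methyl ether (MOMCl), COCCl
Why: The same phenol O-alkylation as in step 1 masks the ring D phenol and stops the vinylphenol from polymerising.

Step 4
Reactants: 5 4-ethenyl-2-methoxy-1-(methoxymethoxy)benzene; 6 4-bromo-2,6-difluorobenzonitrile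
Product: 7 2,6-difluoro-4-{(E)-2-[3-methoxy-4-(methoxymethoxy)phenyl]ethenyl}benzonitrile
Conditions: Pd(OAc)2 (2 mol %), P(o-tol)3 (6 mol %), Et3N, MeCN, 80 °C
Reagents that add atoms: none
Why: Mizoroki–Heck reaction in which the electron-poor aryl bromide adds to zerovalent palladium fast, and syn insertion of the styrene followed by syn β-hydride elimination gives only the (E)-stilbene while the C–F bonds stay intact.

Step 5
Reactants: 7 2,6-difluoro-4-{(E)-2-[3-methoxy-4-(methoxymethoxy)phenyl]ethenyl}benzonitrile; 3 [3-methoxy-4-(methoxymethoxy)phenyl]methanol (2.3 equiv)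
Product: 8 2,6-bis{[3-methoxy-4-(methoxymethoxy)phenyl]methoxy}-4-{(E)-2-[3-methoxy-4-(methoxymethoxy)phenyl]ethenyl}benzonitrile
Conditions: NaH (2.5 equiv), DMF, 0 → 50 °C
Reagents that add atoms: none
Why: Twofold nucleophilic aromatic substitution (SNAr) in which both fluorides, each ortho to the nitrile, are displaced by the benzylic alkoxide through Meisenheimer intermediates, giving a symmetric ring A with no need to tell the two oxygens apart.

Step 6
Reactants: 9 5-bromobenzene-1,3-diol
Product: 10 1-bromo-3,5-bis(methoxymethoxy)benzene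
Conditions: MOMCl (2.6 equiv), iPr2NEt (3 equiv), CH2Cl2, 0 °C → rt
Reagents that add atoms: chloromethyl methyl ether (MOMCl), COCCl
Why: Twofold phenol O-alkylation as in step 1 masks ring C for the lithiation.

Step 7
Reactants: 10 1-bromo-3,5-bis(methoxymethoxy)benzene (1.4 equiv); 8 2,6-bis{[3-methoxy-4-(methoxymethoxy)phenyl]methoxy}-4-{(E)-2-[3-methoxy-4-(methoxymethoxy)phenyl]ethenyl}benzonitrile
Product: 14 [2,6-bis{[3-methoxy-4-(methoxymethoxy)phenyl]methoxy}-4-{(E)-2-[3-methoxy-4-(methoxymethoxy)phenyl]ethenyl}phenyl][3,5-bis(methoxymethoxy)phenyl]methanone hydrazone (C=N–NH2; either C=N isomer), via aryllithium 11 (not isolated), via N-lithio ketimine 12 (not isolated), via N-H ketimine 13 (not isolated)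
Conditions: n-BuLi, THF, −78 °C; then 8, −78 → 0 °C; AcOH; then N2H4·H2O (15 equiv), EtOH, 70 °C, argon
Reagents that add atoms: hydrazine (as the hydrate), NN
Why: Bromine–lithium exchange and addition of the aryllithium to the nitrile give a hindered N–H ketimine that exchanges with the α-effect nucleophile hydrazine (transimination, ammonia lost), so the doubly ortho-substituted ketone never has to be condensed.

Step 8
Reactants: 14 the hydrazone from step 7
Product: 16 (2S,3R)-cis-3-[3,5-bis(methoxymethoxy)phenyl]-2-[3-methoxy-4-(methoxymethoxy)phenyl]-4-{[3-methoxy-4-(methoxymethoxy)phenyl]methoxy}-6-{(E)-2-[3-methoxy-4-(methoxymethoxy)phenyl]ethenyl}-2,3-dihydro-1-benzofuran, via diazo compound 15 (not isolated)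
Conditions: MnO2 (8 equiv), CH2Cl2, 0 °C, filter; then add slowly to Rh2(R-PTAD)4 (1 mol %), MeCN, 0 °C
Reagents that add atoms: none
Why: Hydrazone oxidation to the diaryldiazomethane, then enantioselective intramolecular 1,5-C–H insertion of the donor/donor dirhodium carbene into a benzylic ether C–H bond; the chiral carboxylate pocket selects the carbene face (C3 = R) and one of the two enantiotopic benzylic hydrogens in a concerted, cis-selective insertion (C2 = S), and because the two ortho benzyloxy groups are homotopic either one gives the same product.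

Step 9
Reactants: 16 the cis-dihydrobenzofuran from step 8
Product: 18 (2R,3R)-trans-3-(3,5-dihydroxyphenyl)-2-(4-hydroxy-3-methoxyphenyl)-6-[(E)-2-(4-hydroxy-3-methoxyphenyl)ethenyl]-2,3-dihydro-1-benzofuran-4-ol (target), via cis epimer 17 (not isolated)
Conditions: HCl (2 M in MeOH)–THF 2:1, n-C12H25SH (10 equiv), 45 °C, argon, dark
Reagents that add atoms: none
Why: Acidic methanolysis removes the five MOM acetals, the surplus (now p-hydroxybenzylic) ether on O4 ionises and is captured by the thiol, and reversible ionisation of the C2–O1 bond through the p-quinone-methide-type cation recloses to the more stable trans ring (thermodynamic epimerisation), so C2 becomes R while C3, which is never ionised, stays R.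

**Compound list**
1 | vanillin | COc1cc(C=O)ccc1O | starting material
2 | 3-methoxy-4-(methoxymethoxy)benzaldehyde | COCOc1ccc(C=O)cc1OC | intermediate
3 | [3-methoxy-4-(methoxymethoxy)phenyl]methanol | COCOc1ccc(CO)cc1OC | intermediate
4 | 2-methoxy-4-vinylphenol | C=Cc1ccc(O)c(OC)c1 | starting material
5 | 4-ethenyl-2-methoxy-1-(methoxymethoxy)benzene | C=Cc1ccc(OCOC)c(OC)c1 | intermediate
6 | 4-bromo-2,6-difluorobenzonitrile | N#Cc1c(F)cc(Br)cc1F | starting material
7 | 2,6-difluoro-4-{(E)-2-[3-methoxy-4-(methoxymethoxy)phenyl]ethenyl}benzonitrile | N#Cc1c(F)cc(/C=C/c2ccc(OCOC)c(OC)c2)cc1F | intermediate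
8 | 2,6-bis{[3-methoxy-4-(methoxymethoxy)phenyl]methoxy}-4-{(E)-styryl (ring D)}benzonitrile | N#Cc1c(OCc2ccc(OCOC)c(OC)c2)cc(/C=C/c2ccc(OCOC)c(OC)c2)cc1OCc1ccc(OCOC)c(OC)c1 | intermediate
9 | 5-bromobenzene-1,3-diol | Oc1cc(O)cc(Br)c1 | starting material
10 | 1-bromo-3,5-bis(methoxymethoxy)benzene | COCOc1cc(Br)cc(OCOC)c1 | intermediate
11 | [3,5-bis(methoxymethoxy)phenyl]lithium | [Li]c1cc(OCOC)cc(OCOC)c1 | intermediate
12 | N-lithio diaryl ketimine (lithium salt of 13) | [Li]N=C(c1cc(OCOC)cc(OCOC)c1)c1c(OCc2ccc(OCOC)c(OC)c2)cc(/C=C/c2ccc(OCOC)c(OC)c2)cc1OCc1ccc(OCOC)c(OC)c1 | intermediate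
13 | N–H diaryl ketimine (ring A)(ring C)C=NH | N=C(c1cc(OCOC)cc(OCOC)c1)c1c(OCc2ccc(OCOC)c(OC)c2)cc(/C=C/c2ccc(OCOC)c(OC)c2)cc1OCc1ccc(OCOC)c(OC)c1 | intermediate
14 | diaryl ketone hydrazone (ring A)(ring C)C=N–NH2 | NN=C(c1cc(OCOC)cc(OCOC)c1)c1c(OCc2ccc(OCOC)c(OC)c2)cc(/C=C/c2ccc(OCOC)c(OC)c2)cc1OCc1ccc(OCOC)c(OC)c1 | intermediate
15 | diaryldiazomethane (ring A)(ring C)C=N2 | [N-]=[N+]=C(c1cc(OCOC)cc(OCOC)c1)c1c(OCc2ccc(OCOC)c(OC)c2)cc(/C=C/c2ccc(OCOC)c(OC)c2)cc1OCc1ccc(OCOC)c(OC)c1 | intermediate
16 | (2S,3R)-cis-dihydrobenzofuran, five MOM groups, O4-benzyl | COCOc1ccc(/C=C/c2cc(OCc3ccc(OCOC)c(OC)c3)c3c(c2)O[C@H](c2ccc(OCOC)c(OC)c2)[C@@H]3c2cc(OCOC)cc(OCOC)c2)cc1OC | intermediate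
17 | (2S,3R)-cis epimer of the target (free pentaphenol) | COc1cc(/C=C/c2cc(O)c3c(c2)O[C@H](c2ccc(O)c(OC)c2)[C@@H]3c2cc(O)cc(O)c2)ccc1O | intermediate
18 | (2R,3R)-trans-3-(3,5-dihydroxyphenyl)-2-(4-hydroxy-3-methoxyphenyl)-6-[(E)-2-(4-hydroxy-3-methoxyphenyl)ethenyl]-2,3-dihydro-1-benzofuran-4-ol | COc1cc(/C=C/c2cc(O)c3c(c2)O[C@@H](c2ccc(O)c(OC)c2)[C@@H]3c2cc(O)cc(O)c2)ccc1O | target

**Totals**
Total step count: 9. Longest linear sequence: 6 steps (1, 2, 5, 7, 8, 9 from vanillin; equally 3, 4, 5, 7, 8, 9 from 2-methoxy-4-vinylphenol).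

**The three steps most likely to fail**

Step 8 (most likely). The carbene carbon carries a 2,6-disubstituted aryl ring, which is outside the usual substrate range of this insertion, so enantioselectivity at C3 may drop or diazo decomposition may be slow. Only C3 matters, because step 9 resets C2. Fallback: move stereocontrol from the catalyst to a separation. Setting out from 14, the hydrazone is oxidised as before and diazo compound 15 is decomposed with the achiral, robust catalyst Rh2(esp)2 in CH2Cl2. This closes the ring as the racemate, that is 16 together with its mirror image, the (2R,3S)-cis enantiomer of 16 F1. Preparative chromatography on a chiral stationary phase (amylose tris(3,5-dimethylphenylcarbamate), CO2/MeOH) gives 16, where the route is rejoined.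

Step 9. The vanillyl-type cation set free from O4 can alkylate the electron-rich free phenol rings, and the free polyphenol stilbene sits in warm acid. Fallback: do the cation chemistry first, in an aprotic medium, while all phenols are still masked, and unmask last without protic acid. Setting out from 16, TFA (10 equiv) and 1,3,5-trimethoxybenzene (5 equiv) in CH2Cl2 at −10 °C transfer the surplus benzyl group to the trimethoxybenzene (Friedel–Crafts) and equilibrate C2. This gives the trans phenol (2R,3R)-3-[3,5-bis(methoxymethoxy)phenyl]-2-[3-methoxy-4-(methoxymethoxy)phenyl]-6-{(E)-2-[3-methoxy-4-(methoxymethoxy)phenyl]ethenyl}-2,3-dihydro-1-benzofuran-4-ol F2. The four remaining aryl MOM ethers are then converted with TMSOTf/2,2′-bipyridyl in CH2Cl2 at 0 °C into aryl silyl ethers and hydrolysed with water, which comes back to the route at 18.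

Step 7. Addition to the doubly ortho-substituted nitrile should work, but exchange of the very hindered N–H ketimine 13 with hydrazine requires attack at a shielded carbon and may stall. Fallback: form the N–N bond at nitrogen instead. Setting out from the N-lithio ketimine 12 (made exactly as in step 7), O-(diphenylphosphinyl)hydroxylamine, Ph2P(O)ONH2, in THF at −20 °C → rt aminates the nitrogen anion and gives hydrazone 14 directly, where the route is rejoined. This is a proposed extension of the known electrophilic N-amination of nitrogen anions with this reagent; it makes no compound outside the compound list (F0).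

**Further compounds**
F0 | step 7 | none | none
F1 | step 8 | (2R,3S)-cis enantiomer of 16 | COCOc1ccc(/C=C/c2cc(OCc3ccc(OCOC)c(OC)c3)c3c(c2)O[C@@H](c2ccc(OCOC)c(OC)c2)[C@H]3c2cc(OCOC)cc(OCOC)c2)cc1OC
F2 | step 9 | (2R,3R)-trans-3-[3,5-bis(methoxymethoxy)phenyl]-2-[3-methoxy-4-(methoxymethoxy)phenyl]-6-{(E)-2-[3-methoxy-4-(methoxymethoxy)phenyl]ethenyl}-2,3-dihydro-1-benzofuran-4-ol | COCOc1ccc(/C=C/c2cc(O)c3c(c2)O[C@@H](c2ccc(OCOC)c(OC)c2)[C@@H]3c2cc(OCOC)cc(OCOC)c2)cc1OC
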